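**Retrosynthetic overview**

- The strategy rests on the C2 symmetry of the target about its central CH2–CH2 bond, which joins two identical hexasubstituted benzene rings (each ring carbon carries Br, Br, Br, OH, OH or the benzylic CH2, so no aryl C–H remains).
- The key disconnection is this central C(sp3)–C(sp3) bond, giving two identical 2,3,6-tribromo-4,5-dimethoxybenzyl bromide monomers that are rejoined by reductive homocoupling at the benzylic carbons.
- The monomer is traced back to 4-methylcatechol through Wohl–Ziegler bromination of the methyl group, double O-methylation and exhaustive ring bromination.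
- No ring is formed at any stage: both benzene rings are bought intact in 4-methylcatechol, and a final fourfold O-demethylation releases the target, which has no stereocentres.

Key step: step 4

Remark on the chemistry: the transient species of steps 4 and 5 are drawn in their simplest forms (a free benzylic radical and a cyclic aryl bromoborate), and the free phenols of the target arise only on aqueous work-up.

**Route**

Step 1
Reactants: 1 4-methylcatechol, 2 bromine
Product: 3 3,4,6-tribromo-5-methylbenzene-1,2-diol
Conditions: Br2 (3.1 equiv), AcOH, 10 °C to rt, dark; aq. NaHSO3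
Reagents that add atoms: bromine, BrBr
Why: Electrophilic aromatic bromination, in which each of the three free ring positions is ortho or para to a hydroxyl group and should therefore be substituted in turn, the bisulfite work-up returning any ortho-quinone to the catechol.

Step 2
Reactants: 3 3,4,6-tribromo-5-methylbenzene-1,2-diol, 4 iodomethane
Product: 5 2,3,6-tribromo-4,5-dimethoxytoluene (1,2,4-tribromo-5,6-dimethoxy-3-methylbenzene)
Conditions: MeI (4 equiv), K2CO3 (4 equiv), DMF, N2, rt to 50 °C
Reagents that add atoms: iodomethane, CI
Why: Williamson ether synthesis, in which the bromine-acidified phenols are deprotonated by K2CO3 and alkylated by MeI, masking the catechol against oxidation and quinone methide formation in the following radical and reductive steps.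

Step 3
Reactants: 5 2,3,6-tribromo-4,5-dimethoxytoluene, 6 N-bromosuccinimide
Product: 7 2,3,6-tribromo-4,5-dimethoxybenzyl bromide
Conditions: NBS (1.05 equiv), AIBN (5 mol%), PhCF3, 85 °C
Reagents that add atoms: N-bromosuccinimide, O=C1CCC(=O)N1Br
Why: Wohl–Ziegler radical bromination, which should be clean because the methyl group holds the only benzylic C–H bonds, the ring has no C–H for competing substitution, and the two ortho bromines retard a second bromination at the CH2Br carbon.

Step 4
Reactants: 7 2,3,6-tribromo-4,5-dimethoxybenzyl bromide (two molecules)
Product: 9 1,2-bis(2,3,6-tribromo-4,5-dimethoxyphenyl)ethane, via benzylic radical 8 (not isolated)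
Conditions: Cp2TiCl2 (1.3 equiv), Mn dust, degassed THF, rt (green Cp2TiCl); solution cannulated off the metal and added dropwise to 7 in THF, rt, Ar; 1 M HCl
Reagents that add atoms: none
Why: Wurtz-type reductive homocoupling, in which Cp2TiCl, a mild one-electron reductant of trivalent titanium, takes the benzylic bromine atom of 7 by inner-sphere halogen abstraction to give the primary benzylic radical 8 and Cp2TiClBr, and two radicals 8 combine at their exocyclic carbons to form the central CH2–CH2 bond of 9. The closest known reaction type is the Cp2TiCl-mediated homocoupling of benzylic bromides to bibenzyls, which is established in the presence of aryl halides. No ring is closed and no stereocentre is created, so only chemoselectivity and site selectivity matter. Chemoselectivity for the one C(sp3)–Br bond over the three aryl C–Br bonds of each monomer rests on the much weaker benzylic bond and on a reductant too mild to reduce aryl bromides. Coupling can take place only at the exocyclic carbon because every ring carbon already carries Br, OMe or the CH2 group, which closes off head-to-ring coupling. Dropwise addition of the titanium reagent to concentrated 7 keeps the radical concentration high relative to trivalent titanium, so that a radical captured by a second titanium centre, which would either alkylate 7 to the same product or end as recyclable toluene 5 on work-up, should stay a minor channel.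

Step 5
Reactants: 9 1,2-bis(2,3,6-tribromo-4,5-dimethoxyphenyl)ethane, 10 boron tribromide
Product: 12 1,2-bis(2,3,6-tribromo-4,5-dihydroxyphenyl)ethane, via cyclic bis(bromoborate) 11 (not isolated)
Conditions: BBr3 (6 equiv), CH2Cl2, −78 °C to rt; then ice/H2O
Reagents that add atoms: boron tribromide, BrB(Br)Br (its boron and one bromine are carried only in intermediate 11 and leave on hydrolysis; no atom of it remains in 12)
Why: Lewis acid-mediated aryl methyl ether cleavage, in which BBr3 coordinates each ether oxygen, bromide removes the methyl group as MeBr to give the cyclic aryl bromoborate 11, and water hydrolyses the B–O bonds to the two catechols while the aryl C–Br bonds and the CH2–CH2 link are inert.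

**Compound list**

1 | 4-methylcatechol (4-methylbenzene-1,2-diol) | Cc1ccc(O)c(O)c1 | starting material
2 | bromine | BrBr | starting material
3 | 3,4,6-tribromo-5-methylbenzene-1,2-diol | Cc1c(Br)c(O)c(O)c(Br)c1Br | intermediate
4 | iodomethane | CI | starting material
5 | 2,3,6-tribromo-4,5-dimethoxytoluene (1,2,4-tribromo-5,6-dimethoxy-3-methylbenzene) | Cc1c(Br)c(OC)c(OC)c(Br)c1Br | intermediate
6 | N-bromosuccinimide | O=C1CCC(=O)N1Br | starting material
7 | 2,3,6-tribromo-4,5-dimethoxybenzyl bromide (1,2,4-tribromo-3-(bromomethyl)-5,6-dimethoxybenzene) | BrCc1c(Br)c(OC)c(OC)c(Br)c1Br | intermediate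
8 | 2,3,6-tribromo-4,5-dimethoxybenzyl radical (not isolated) | [CH2]c1c(Br)c(OC)c(OC)c(Br)c1Br | intermediate
9 | 1,2-bis(2,3,6-tribromo-4,5-dimethoxyphenyl)ethane | COc1c(OC)c(Br)c(CCc2c(Br)c(OC)c(OC)c(Br)c2Br)c(Br)c1Br | intermediate
10 | boron tribromide | BrB(Br)Br | starting material
11 | 1,2-bis(2,4,6,7-tetrabromo-1,3,2-benzodioxaborol-5-yl)ethane (not isolated) | BrB1Oc2c(Br)c(Br)c(CCc3c(Br)c(Br)c4OB(Br)Oc4c3Br)c(Br)c2O1 | intermediate
12 | 1,2-bis(2,3,6-tribromo-4,5-dihydroxyphenyl)ethane (CNP0231032.0) | Oc1c(O)c(Br)c(CCc2c(Br)c(O)c(O)c(Br)c2Br)c(Br)c1Br | target

**Step count**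

Total step count: 5
Longest linear sequence: 5 steps (1 to 3 to 5 to 7 to 9 to 12)

**Steps most likely to fail**

1. Step 4 (homocoupling). The radical, flanked by two ortho bromines, may combine slowly and be reduced a second time instead; protonation of the resulting organotitanium on work-up would amount to hydrodebromination back to 5. The fallback sets out from 7 and returns at 9, making the same benzylic carbon–carbon bond as an alkene by polar chemistry. One portion of 7 is heated with PPh3 in toluene to give (2,3,6-tribromo-4,5-dimethoxybenzyl)triphenylphosphonium bromide F1. A second portion is converted by Kornblum oxidation (DMSO, NaHCO3, 100 °C) into 2,3,6-tribromo-4,5-dimethoxybenzaldehyde F2. F1 is deprotonated with KOtBu in THF to (2,3,6-tribromo-4,5-dimethoxybenzylidene)triphenylphosphorane F3, which is not isolated; no aryne can arise because the ring has no hydrogen. Wittig olefination of F2 by this ylide should give 1,2-bis(2,3,6-tribromo-4,5-dimethoxyphenyl)ethene F4, of either double-bond geometry. Diimide reduction (TsNHNH2, NaOAc, THF/H2O, reflux) should then saturate the C=C bond without touching the aryl C–Br bonds and deliver 9.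

2. Step 1 (exhaustive bromination). The free catechol may be oxidized by bromine to the ortho-quinone, and once the ring is filled the side chain may be attacked through the quinone methide tautomer that the hydroxyl para to the methyl group allows; alternatively the reaction may stall before the third, most hindered substitution. The fallback sets out from 1 and returns at 5, bypassing 3 by reversing the order of protection and halogenation. Compound 1 is first O-methylated (MeI, K2CO3, DMF) to 3,4-dimethoxytoluene F5, which can neither be oxidized to a quinone nor tautomerize. Exhaustive ring bromination of F5 with excess Br2 and Fe powder (FeBr3 formed in the flask) in CH2Cl2 in the dark should then give 5 directly.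

3. Step 5 (global demethylation). Cleavage of the four ortho-brominated methyl ethers may stop short because partly demethylated boron complexes precipitate, and long exposure to HBr may cause loss or migration of ring bromine on the liberated electron-rich rings. The fallback sets out from 3 and returns at 12, changing the protecting group so that the last step is a mild transesterification. Compound 3 is acetylated (Ac2O, pyridine) to 3,4,6-tribromo-5-methyl-1,2-phenylene diacetate F6. Wohl–Ziegler bromination (NBS, AIBN, PhCF3) gives 3,4,6-tribromo-5-(bromomethyl)-1,2-phenylene diacetate F7. The same Cp2TiCl homocoupling, through the 4,5-diacetoxy-2,3,6-tribromobenzyl radical F8 (not isolated), should give 1,2-bis(4,5-diacetoxy-2,3,6-tribromophenyl)ethane F9. Acid methanolysis (HCl in MeOH, rt) then releases 12.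

**Further compounds**

F1 | step 4 | (2,3,6-tribromo-4,5-dimethoxybenzyl)triphenylphosphonium bromide | [Br-].COc1c(OC)c(Br)c(C[P+](c2ccccc2)(c2ccccc2)c2ccccc2)c(Br)c1Br
F2 | step 4 | 2,3,6-tribromo-4,5-dimethoxybenzaldehyde | COc1c(OC)c(Br)c(C=O)c(Br)c1Br
F3 | step 4 | (2,3,6-tribromo-4,5-dimethoxybenzylidene)triphenylphosphorane (not isolated) | COc1c(OC)c(Br)c(C=P(c2ccccc2)(c2ccccc2)c2ccccc2)c(Br)c1Br
F4 | step 4 | 1,2-bis(2,3,6-tribromo-4,5-dimethoxyphenyl)ethene (either geometry) | COc1c(OC)c(Br)c(C=Cc2c(Br)c(OC)c(OC)c(Br)c2Br)c(Br)c1Br
F5 | step 1 | 3,4-dimethoxytoluene (1,2-dimethoxy-4-methylbenzene) | COc1ccc(C)cc1OC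
F6 | step 5 | 3,4,6-tribromo-5-methyl-1,2-phenylene diacetate | CC(=O)Oc1c(OC(C)=O)c(Br)c(C)c(Br)c1Br
F7 | step 5 | 3,4,6-tribromo-5-(bromomethyl)-1,2-phenylene diacetate | CC(=O)Oc1c(OC(C)=O)c(Br)c(CBr)c(Br)c1Br
F8 | step 5 | 4,5-diacetoxy-2,3,6-tribromobenzyl radical (not isolated) | CC(=O)Oc1c(OC(C)=O)c(Br)c([CH2])c(Br)c1Br
F9 | step 5 | 1,2-bis(4,5-diacetoxy-2,3,6-tribromophenyl)ethane | CC(=O)Oc1c(OC(C)=O)c(Br)c(CCc2c(Br)c(OC(C)=O)c(OC(C)=O)c(Br)c2Br)c(Br)c1Br
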